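The bond on which everything rests joins the benzylic carbinol carbon C-1 of the propane chain to the guaiacyl ring carbon para to the phenolic oxygen. The key step adds a 4-silyloxy-3-methoxyphenyllithium to an (S)-2-aryloxy-3-silyloxypropanal: one operation joins the guaiacyl ring to the syringyl-bearing C3 chain and creates the C-1 hydroxyl stereocenter. It exploits the neighbouring C-2 stereocenter and its hindered, poorly chelating syringyl ether oxygen, which should steer polar Felkin–Anh attack to the 1,2-anti (erythro, 1R,2S) product. The aldehyde precursor carries C-2 from methyl (R)-glycerate, inverted by Mitsunobu etherification with syringaldehyde; a single global desilylation then liberates the target.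

Key step: step 7

Remark: the target SMILES corresponds to (1R,2S) in propane numbering (C-1 benzylic carbinol, C-2 aryloxy carbon), i.e. the erythro isomer. Methyl (R)-glycerate is taken as a commercial chiral-pool material.

**Step 1**
Reactants: 1 methyl (2R)-2,3-dihydroxypropanoate
Product: 2 methyl (2R)-3-[(tert-butyldimethylsilyl)oxy]-2-hydroxypropanoate
Conditions: TBSCl (1.05 equiv), imidazole, CH2Cl2, 0 °C
Reagents that add atoms: tert-butyldimethylsilyl chloride, CC(C)(C)[Si](C)(C)Cl
Why: Selective silylation of the primary hydroxyl should occur because the secondary α-hydroxy ester OH is more hindered and less nucleophilic; the stereocenter is not touched.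

**Step 2**
Reactants: 2 methyl (2R)-3-[(tert-butyldimethylsilyl)oxy]-2-hydroxypropanoate; 3 syringaldehyde (4-hydroxy-3,5-dimethoxybenzaldehyde)
Product: 4 methyl (2S)-3-[(tert-butyldimethylsilyl)oxy]-2-(4-formyl-2,6-dimethoxyphenoxy)propanoate
Conditions: PPh3, DIAD, THF, 0 °C → rt
Reagents that add atoms: none
Why: Mitsunobu etherification of an α-hydroxy ester with an acidic para-formyl phenol should proceed by SN2 displacement with inversion, turning the (R)-carbinol into the (S)-aryl ether that becomes C-2 of the target.

**Step 3**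
Reactants: 4 methyl (2S)-3-[(tert-butyldimethylsilyl)oxy]-2-(4-formyl-2,6-dimethoxyphenoxy)propanoate
Product: 5 methyl (2S)-3-[(tert-butyldimethylsilyl)oxy]-2-[4-(hydroxymethyl)-2,6-dimethoxyphenoxy]propanoate
Conditions: NaBH4 (0.5 equiv), THF/MeOH, −10 °C, short reaction time; aq. NH4Cl
Reagents that add atoms: none
Why: Chemoselective borohydride reduction of the aryl aldehyde should be much faster than attack on the methyl ester at low temperature, and the brief, cold conditions should spare the α-stereocenter.

**Step 4**
Reactants: 5 methyl (2S)-3-[(tert-butyldimethylsilyl)oxy]-2-[4-(hydroxymethyl)-2,6-dimethoxyphenoxy]propanoate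
Product: 6 methyl (2S)-3-[(tert-butyldimethylsilyl)oxy]-2-[4-({[tert-butyldimethylsilyl]oxy}methyl)-2,6-dimethoxyphenoxy]propanoate
Conditions: TBSCl, imidazole, DMF, rt
Reagents that add atoms: tert-butyldimethylsilyl chloride, CC(C)(C)[Si](C)(C)Cl
Why: Standard silylation of a primary benzylic alcohol masks the only acidic proton before the organolithium step and uses the same protecting group as the other hydroxyls.

**Step 5**
Reactants: 6 methyl (2S)-3-[(tert-butyldimethylsilyl)oxy]-2-[4-({[tert-butyldimethylsilyl]oxy}methyl)-2,6-dimethoxyphenoxy]propanoate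
Product: 8 (2S)-3-[(tert-butyldimethylsilyl)oxy]-2-[4-({[tert-butyldimethylsilyl]oxy}methyl)-2,6-dimethoxyphenoxy]propanal, via aluminium hemiacetal 7 (not isolated)
Conditions: DIBAL-H (1.1 equiv), CH2Cl2, −78 °C; MeOH, then aq. Rochelle salt; crude aldehyde used at once
Reagents that add atoms: none
Why: Partial DIBAL-H reduction of an α-oxygenated ester should stop at the chelate-stabilised tetrahedral aluminium hemiacetal at −78 °C, which releases the aldehyde only on work-up, so the C-2 configuration should be kept.

**Step 6**
Reactants: 9 4-bromo-2-methoxyphenol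
Product: 10 (4-bromo-2-methoxyphenoxy)(tert-butyl)dimethylsilane
Conditions: TBSCl, imidazole, DMF, rt
Reagents that add atoms: tert-butyldimethylsilyl chloride, CC(C)(C)[Si](C)(C)Cl
Why: Routine phenol silylation gives an aryl bromide that tolerates bromine–lithium exchange and is unmasked in the final fluoride step.

**Step 7**
Reactants: 10 (4-bromo-2-methoxyphenoxy)(tert-butyl)dimethylsilane; 8 (2S)-3-[(tert-butyldimethylsilyl)oxy]-2-[4-({[tert-butyldimethylsilyl]oxy}methyl)-2,6-dimethoxyphenoxy]propanal
Product: 12 (1R,2S)-1-{4-[(tert-butyldimethylsilyl)oxy]-3-methoxyphenyl}-3-[(tert-butyldimethylsilyl)oxy]-2-[4-({[tert-butyldimethylsilyl]oxy}methyl)-2,6-dimethoxyphenoxy]propan-1-ol, via aryllithium 11 (not isolated)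
Conditions: 10 (1.3 equiv), n-BuLi (1.25 equiv), THF, −78 °C; then 8 in THF, −78 °C; aq. NH4Cl at −78 °C
Reagents that add atoms: none
Why: Bromine–lithium exchange on 10 gives aryllithium 11, which adds 1,2 to the aldehyde carbonyl of 8 to give the lithium alkoxide of 12, protonated on quench. The closest known reaction type is the substrate-controlled (polar Felkin–Anh / Cornforth–Evans) addition of aryllithium reagents to α-alkoxy aldehydes. No ring is closed. The new C-1 stereocenter is controlled by the existing C-2 stereocenter: with the C–OAr bond antiperiplanar to the forming bond, the aryl group should enter past the C-2 hydrogen and not past CH2OTBS, which for the (S)-aldehyde gives the (1R,2S), 1,2-anti (erythro) alcohol. The step needs non-chelation facial selectivity and addition in place of enolisation; the weakly basic aryl ether oxygen and the bulky silyl ether are poor chelators, THF-solvated lithium at −78 °C disfavours a chelate, and an aryllithium should add faster than it deprotonates. The lithium sits para to the silyloxy group, so no silyl migration to carbon should interfere.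

**Step 8**
Reactants: 12 (1R,2S)-1-{4-[(tert-butyldimethylsilyl)oxy]-3-methoxyphenyl}-3-[(tert-butyldimethylsilyl)oxy]-2-[4-({[tert-butyldimethylsilyl]oxy}methyl)-2,6-dimethoxyphenoxy]propan-1-ol
Product: 13 (1R,2S)-1-(4-hydroxy-3-methoxyphenyl)-2-[4-(hydroxymethyl)-2,6-dimethoxyphenoxy]propane-1,3-diol
Conditions: TBAF (3.5 equiv), AcOH (3.5 equiv), THF, 0 °C → rt; neutral work-up
Reagents that add atoms: none
Why: Fluoride-mediated global desilylation should cleave the phenolic and both primary TBS ethers, while the acetic acid buffer keeps the medium near neutral so that the p-hydroxybenzylic C-1 centre should not epimerise through a quinone methide.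

**Compound list**
1 | methyl (2R)-2,3-dihydroxypropanoate (methyl D-glycerate) | COC(=O)[C@H](O)CO | starting material
2 | methyl (2R)-3-[(tert-butyldimethylsilyl)oxy]-2-hydroxypropanoate | COC(=O)[C@H](O)CO[Si](C)(C)C(C)(C)C | intermediate
3 | syringaldehyde (4-hydroxy-3,5-dimethoxybenzaldehyde) | COc1cc(C=O)cc(OC)c1O | starting material
4 | methyl (2S)-3-[(tert-butyldimethylsilyl)oxy]-2-(4-formyl-2,6-dimethoxyphenoxy)propanoate | COC(=O)[C@H](CO[Si](C)(C)C(C)(C)C)Oc1c(OC)cc(C=O)cc1OC | intermediate
5 | methyl (2S)-3-[(tert-butyldimethylsilyl)oxy]-2-[4-(hydroxymethyl)-2,6-dimethoxyphenoxy]propanoate | COC(=O)[C@H](CO[Si](C)(C)C(C)(C)C)Oc1c(OC)cc(CO)cc1OC | intermediate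
6 | methyl (2S)-3-[(tert-butyldimethylsilyl)oxy]-2-[4-({[tert-butyldimethylsilyl]oxy}methyl)-2,6-dimethoxyphenoxy]propanoate | COC(=O)[C@H](CO[Si](C)(C)C(C)(C)C)Oc1c(OC)cc(CO[Si](C)(C)C(C)(C)C)cc1OC | intermediate
7 | aluminium hemiacetal from 6 and DIBAL-H (diisobutylaluminium alkoxide of the methyl hemiacetal, hemiacetal carbon undefined, C-2 S) | COC(O[Al](CC(C)C)CC(C)C)[C@H](CO[Si](C)(C)C(C)(C)C)Oc1c(OC)cc(CO[Si](C)(C)C(C)(C)C)cc1OC | intermediate
8 | (2S)-3-[(tert-butyldimethylsilyl)oxy]-2-[4-({[tert-butyldimethylsilyl]oxy}methyl)-2,6-dimethoxyphenoxy]propanal | O=C[C@H](CO[Si](C)(C)C(C)(C)C)Oc1c(OC)cc(CO[Si](C)(C)C(C)(C)C)cc1OC | intermediate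
9 | 4-bromo-2-methoxyphenol | COc1cc(Br)ccc1O | starting material
10 | (4-bromo-2-methoxyphenoxy)(tert-butyl)dimethylsilane | COc1cc(Br)ccc1O[Si](C)(C)C(C)(C)C | intermediate
11 | {4-[(tert-butyldimethylsilyl)oxy]-3-methoxyphenyl}lithium | COc1cc([Li])ccc1O[Si](C)(C)C(C)(C)C | intermediate
12 | (1R,2S)-1-{4-[(tert-butyldimethylsilyl)oxy]-3-methoxyphenyl}-3-[(tert-butyldimethylsilyl)oxy]-2-[4-({[tert-butyldimethylsilyl]oxy}methyl)-2,6-dimethoxyphenoxy]propan-1-ol | COc1cc([C@@H](O)[C@H](CO[Si](C)(C)C(C)(C)C)Oc2c(OC)cc(CO[Si](C)(C)C(C)(C)C)cc2OC)ccc1O[Si](C)(C)C(C)(C)C | intermediate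
13 | (1R,2S)-1-(4-hydroxy-3-methoxyphenyl)-2-[4-(hydroxymethyl)-2,6-dimethoxyphenoxy]propane-1,3-diol | COc1cc([C@@H](O)[C@H](CO)Oc2c(OC)cc(CO)cc2OC)ccc1O | target

**Step count**
Total steps: 8. Longest linear sequence: 7 (steps 1–5, 7, 8); step 6 prepares the second fragment.

**Steps most likely to fail**

1. Step 7. The facial selectivity of the aryllithium addition may be poor if the aryloxy oxygen and its flanking methoxy groups bind lithium and a chelated transition state competes with the polar Felkin–Anh one; some enolisation of the aldehyde may also occur. Fallback: set out from 12 as obtained, whatever its composition at C-1, and oxidise it with Dess–Martin periodinane and NaHCO3 in CH2Cl2 to the aryl ketone (2S)-1-{4-[(tert-butyldimethylsilyl)oxy]-3-methoxyphenyl}-3-[(tert-butyldimethylsilyl)oxy]-2-[4-({[tert-butyldimethylsilyl]oxy}methyl)-2,6-dimethoxyphenoxy]propan-1-one F1. Reduction of this ketone with Zn(BH4)2 in Et2O at −30 °C should be chelation-controlled. Zinc bridges the carbonyl and the α-aryloxy oxygen, and hydride should attack the face carrying the C-2 hydrogen, away from CH2OTBS. This gives the same (1R,2S) alcohol, and the route is rejoined at 12. The C-1 centre is then set by hydride delivery and not by the aryl addition.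

2. Step 2. The SN2 displacement may be slow because the phenol oxygen is flanked by two methoxy groups; elimination of the activated alcohol to an acrylate, alkylation of the reduced azodicarboxylate, or partial loss of configuration may then compete. Fallback: set out from 2 and convert it with Tf2O and 2,6-lutidine in CH2Cl2 at −78 °C into methyl (2R)-3-[(tert-butyldimethylsilyl)oxy]-2-{[(trifluoromethyl)sulfonyl]oxy}propanoate F2. Displacement of the triflate by the potassium phenoxide of 3 (K2CO3, MeCN, 0 °C → rt) should proceed with clean inversion and rejoin the route at 4.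

3. Step 5. The partial reduction may overshoot to the primary alcohol or stop short, and the α-aryloxy aldehyde may epimerise or lose silanol by β-elimination during the aluminium work-up. Fallback: set out from 6 and reduce the ester completely with LiBH4 in THF at 0 °C (short reaction time and neutral work-up, to avoid 1,3-silyl migration between the two primary oxygens) to (2R)-3-[(tert-butyldimethylsilyl)oxy]-2-[4-({[tert-butyldimethylsilyl]oxy}methyl)-2,6-dimethoxyphenoxy]propan-1-ol F3. The descriptor changes only through CIP priorities; the spatial arrangement is unchanged. Oxidation with Dess–Martin periodinane and NaHCO3 in CH2Cl2 at 0 °C under non-basic conditions should then give the aldehyde, rejoining the route at 8.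

**Further compounds**
F1 | step 7 | (2S)-1-{4-[(tert-butyldimethylsilyl)oxy]-3-methoxyphenyl}-3-[(tert-butyldimethylsilyl)oxy]-2-[4-({[tert-butyldimethylsilyl]oxy}methyl)-2,6-dimethoxyphenoxy]propan-1-one | COc1cc(C(=O)[C@H](CO[Si](C)(C)C(C)(C)C)Oc2c(OC)cc(CO[Si](C)(C)C(C)(C)C)cc2OC)ccc1O[Si](C)(C)C(C)(C)C
F2 | step 2 | methyl (2R)-3-[(tert-butyldimethylsilyl)oxy]-2-{[(trifluoromethyl)sulfonyl]oxy}propanoate | COC(=O)[C@H](OS(=O)(=O)C(F)(F)F)CO[Si](C)(C)C(C)(C)C
F3 | step 5 | (2R)-3-[(tert-butyldimethylsilyl)oxy]-2-[4-({[tert-butyldimethylsilyl]oxy}methyl)-2,6-dimethoxyphenoxy]propan-1-ol | OC[C@H](CO[Si](C)(C)C(C)(C)C)Oc1c(OC)cc(CO[Si](C)(C)C(C)(C)C)cc1OC
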